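**Retrosynthetic overview**
1. The target comes from its tris-silyl ether; the enone tail is attached by adding an (E)-alkenylzinc reagent (from 2-methylbut-3-yn-2-ol TMS ether) to a neopentyl aldehyde, then oxidising.
2. The C4–C5 bond and the Z-trisubstituted alkene are made together by allylboration of a lactol with an α-(arylmethyl)-2-methylallyl boronate. The boronate comes from 2-bromo-6-methylphenol (para C–O bond by Teuber oxidation) and isoprene monoxide.
3. The lactol comes from a δ-lactone, made in the key C–O bond-forming step: a catalytic enantioselective Baeyer–Villiger desymmetrisation of meso cis-1,5-dimethylbicyclo[3.3.0]octan-3-one, which fixes both quaternary centres.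
4. The meso ketone comes from commercial cis-1,5-dimethylbicyclo[3.3.0]octane-3,7-dione by mono-deoxygenation.
5. Ring order: the cyclopentane and the arene are bought; the only ring made is the δ-lactone (ring expansion, step 3), and it is reopened in step 9.

Assumption: compounds 1, 8, 12 and 19 are bought. The sense of induction of the new catalyst in step 3 cannot be predicted, so the ligand antipode is fixed by a pilot run (chiral GC of 6).

**Route**

Step 1
Reactants: 1 cis-1,5-dimethylbicyclo[3.3.0]octane-3,7-dione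
Product: 2 cis-1,5-dimethylbicyclo[3.3.0]octane-3,7-dione mono(2,2-dimethylpropane-1,3-diyl) ketal
Conditions: 2,2-dimethylpropane-1,3-diol (1.0 equiv), TsOH·H2O (cat.), PhH, reflux (Dean–Stark)
Reagents that add atoms: 2,2-dimethylpropane-1,3-diol, OCC(C)(C)CO
Why: Acid-catalysed ketalisation with one equivalent of diol gives the monoketal statistically (bis-ketal and 1 are recycled); the cis ring fusion is not touched.

Step 2
Reactants: 2 monoketal
Product: 5 cis-1,5-dimethylbicyclo[3.3.0]octan-3-one (meso), via ketal hydrazone 3 (not isolated), via deoxygenated ketal 4 (not isolated)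
Conditions: N2H4·H2O, KOH, (HOCH2CH2)2O, 130 → 200 °C; then 2 M HCl, THF, 40 °C
Reagents that add atoms: water, O
Why: Wolff–Kishner (Huang–Minlon) reduction removes the free carbonyl through hydrazone 3 while the base-stable ketal survives, and the acidic work-up hydrolyses ketal 4 to the meso ketone; the ring fusion stays cis.

Step 3
Reactants: 5 cis-1,5-dimethylbicyclo[3.3.0]octan-3-one
Product: 6 (4aR,7aR)-4a,7a-dimethylhexahydrocyclopenta[c]pyran-3(1H)-one
Conditions: Sc(OTf)3 (5 mol%), chiral N,N′-dioxide L* (5.5 mol%; propane-1,3-diyl-bridged bis[pipecolic acid 2,6-diisopropylanilide N-oxide], antipode chosen in a pilot run), mCPBA (1.3 equiv), EtOAc, −20 °C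
Reagents that add atoms: mCPBA, OOC(=O)c1cccc(Cl)c1
Why: Proposed new method: a Sc(OTf)3/chiral N,N′-dioxide complex is asked to desymmetrise a meso cyclopentanone whose only stereocentres are two β-quaternary ring-fusion carbons; trivalent scandium activates the ketone and then chelates the Criegee adduct through the hemiperketal oxygen and the peracid carbonyl, so the O–O bond is held in one of two mirror-related orientations, and the anilide arms, which clash with one angular methyl only, decide which enantiotopic CH2 is antiperiplanar to O–O and migrates (oxygen enters on the side of the S-configured ring-fusion carbon, both quaternary centres untouched), giving the (4aR,7aR) lactone; the closest known reaction type is the Sc(OTf)3/N,N′-dioxide-catalysed desymmetrising Baeyer–Villiger oxidation of 4-substituted cyclohexanones and 3-substituted cyclobutanones, not yet shown for cyclopentanones or for substrates differentiated only at β-quaternary carbons.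

Step 4
Reactants: 6 lactone
Product: 7 (4aR,7aR)-4a,7a-dimethyloctahydrocyclopenta[c]pyran-3-ol (lactol; anomer mixture)
Conditions: iBu2AlH (1.1 equiv), CH2Cl2, −78 °C; aq. KNaC4H4O6
Reagents that add atoms: none
Why: Partial reduction of a δ-lactone with iBu2AlH at −78 °C stops at the aluminium hemiacetal, which gives the lactol on work-up; the quaternary centres are not involved.

Step 5
Reactants: 8 2-bromo-6-methylphenol
Product: 10 2-bromo-6-methylbenzene-1,4-diol, via 2-bromo-6-methyl-1,4-benzoquinone 9 (not isolated)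
Conditions: K2[ON(SO3)2] (2.5 equiv), KH2PO4, acetone/H2O, 0 °C → rt; then aq. Na2S2O4, EtOAc
Reagents that add atoms: potassium nitrosodisulfonate K2[ON(SO3)2], [K+].[K+].[O]N(S(=O)(=O)[O-])S(=O)(=O)[O-]
Why: Teuber oxidation: two equivalents of the nitroxyl radical salt turn the 2,6-disubstituted phenol into the para-quinone (new C–O bond at the free para carbon), and Na2S2O4 reduces quinone 9 to the hydroquinone.

Step 6
Reactants: 10 2-bromo-6-methylbenzene-1,4-diol
Product: 11 1-bromo-2,5-bis(tert-butyldimethylsilyloxy)-3-methylbenzene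
Conditions: TBSCl (2.6 equiv), imidazole, DMF, 40 °C
Reagents that add atoms: TBSCl, CC(C)(C)[Si](C)(C)Cl
Why: Standard imidazole-mediated silylation of both phenols, which masks the air-sensitive hydroquinone until the last step.

Step 7
Reactants: 11 aryl bromide; 12 2-methyl-2-vinyloxirane (isoprene monoxide)
Product: 15 methyl 4-[2,5-bis(tert-butyldimethylsilyloxy)-3-methylphenyl]-2-methylbut-2-en-1-yl carbonate (E/Z mixture; E major), via arylmagnesium bromide 13 (not isolated), via bromomagnesium allylic alkoxide 14 (not isolated)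
Conditions: Mg, LiCl, THF, rt; CuI (10 mol%), 12, −30 °C; then ClCO2Me, −30 °C → rt
Reagents that add atoms: methyl chloroformate, COC(=O)Cl
Why: Magnesium insertion followed by copper-catalysed SN2′ (1,4-) opening of the vinyl epoxide by the aryl Grignard reagent makes the Ar–CH2 bond, and the alkoxide is trapped in the same flask as the carbonate; alkene geometry does not matter because it is erased in step 8.

Step 8
Reactants: 15 allylic carbonate
Product: 16 rac-2-{1-[2,5-bis(tert-butyldimethylsilyloxy)-3-methylphenyl]-3-methylbut-3-en-2-yl}-4,4,5,5-tetramethyl-1,3,2-dioxaborolane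
Conditions: CuCl (5 mol%), Xantphos (5 mol%), KOtBu (10 mol%), B2pin2 (1.3 equiv), THF, rt
Reagents that add atoms: bis(pinacolato)diboron, CC1(C)OB(OC1(C)C)B1OC(C)(C)C(C)(C)O1
Why: Copper-catalysed γ-selective (SN2′) allylic borylation: the boryl-copper species delivers boron to the CH carbon and expels the carbonate, so both alkene isomers of 15 converge on the same racemic secondary allylboronate (its stereocentre is destroyed in step 9).

Step 9
Reactants: 7 lactol; 16 allylboronate (1.5 equiv)
Product: 17 (Z)-6-[2,5-bis(tert-butyldimethylsilyloxy)-3-methylphenyl]-1-[(1R,2R)-2-(hydroxymethyl)-1,2-dimethylcyclopentyl]-4-methylhex-4-en-2-ol (C2 epimers)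
Conditions: PhMe, 60 °C, 36 h; aq. NaHCO3 work-up
Reagents that add atoms: none
Why: Carbonyl allylboration of the open hydroxy-aldehyde tautomer of 7 through a closed chair transition state: the α-CH2Ar group of 16 sits axial to avoid A(1,2) strain with the 2-methyl group, so the new trisubstituted alkene is Z (CH2Ar cis to the new CH2, expected above 10:1); the ring stereocentres are untouched and the mixed carbinol centre is erased in step 10.

Step 10
Reactants: 17 diol
Product: 18 (1R,2R)-2-{(Z)-6-[2,5-bis(tert-butyldimethylsilyloxy)-3-methylphenyl]-4-methyl-2-oxohex-4-en-1-yl}-1,2-dimethylcyclopentane-1-carbaldehyde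
Conditions: (COCl)2, DMSO, CH2Cl2, −78 °C; iPr2NEt, −78 → −40 °C; pH 7 buffer
Reagents that add atoms: none
Why: Swern oxidation: both hydroxyls become alkoxysulfonium salts before base is added, so no lactol or lactone can form, and the cold amine step with neutral quench keeps the β,γ-unsaturated ketone out of conjugation and suppresses aldol closure onto the aldehyde, which is α-quaternary and cannot epimerise.

Step 11
Reactants: 18 keto aldehyde; 19 2-methyl-2-(trimethylsilyloxy)but-3-yne (2 equiv)
Product: 22 (Z)-6-[2,5-bis(tert-butyldimethylsilyloxy)-3-methylphenyl]-1-{(1R,2R)-2-[(E)-1-hydroxy-4-methyl-4-(trimethylsilyloxy)pent-2-en-1-yl]-1,2-dimethylcyclopentyl}-4-methylhex-4-en-2-one (carbinol epimers), via alkenylzirconocene chloride 20 (not isolated), via alkenyl(methyl)zinc 21 (not isolated)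
Conditions: 19, Cp2Zr(H)Cl, CH2Cl2, rt; Me2Zn, PhMe, −65 °C; then 18, 0 °C → rt
Reagents that add atoms: none
Why: Syn-hydrozirconation of the terminal alkyne gives the (E)-alkenylzirconocene, transmetalation to zinc and 1,2-addition to the aldehyde gives the (E)-allylic alcohol, and alkenylzinc reagents do not add to the ketone; the carbinol configuration is irrelevant (oxidised in step 12).

Step 12
Reactants: 22 allylic alcohol
Product: 23 (Z)-6-[2,5-bis(tert-butyldimethylsilyloxy)-3-methylphenyl]-4-methyl-1-{(1R,2R)-1,2-dimethyl-2-[(E)-4-methyl-4-(trimethylsilyloxy)pent-2-enoyl]cyclopentyl}hex-4-en-2-one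
Conditions: Dess–Martin periodinane, NaHCO3, CH2Cl2, 0 °C
Reagents that add atoms: none
Why: Buffered Dess–Martin oxidation of the hindered allylic alcohol gives the (E)-enone without moving the skipped Z-alkene or touching the quaternary centres.

Step 13
Reactants: 23 tris-silyl ether
Product: 24 (Z)-6-(2,5-dihydroxy-3-methylphenyl)-1-{(1R,2R)-2-[(E)-4-hydroxy-4-methylpent-2-enoyl]-1,2-dimethylcyclopentyl}-4-methylhex-4-en-2-one (CNP0212540.1)
Conditions: Bu4NF/AcOH (1:1, 3.5 equiv), THF, 0 °C, argon; aq. Na2S2O4 wash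
Reagents that add atoms: none
Why: Fluoride cleaves the two aryl silyl ethers and the tertiary trimethylsilyl ether, and the acetic acid buffer prevents phenoxide or enolate formation, so the Z-β,γ-unsaturated ketone and both stereocentres are kept.

**Compound list**
1 | cis-1,5-dimethylbicyclo[3.3.0]octane-3,7-dione | O=C1C[C@@]2(C)CC(=O)C[C@@]2(C)C1 | starting material
2 | cis-1,5-dimethylbicyclo[3.3.0]octane-3,7-dione mono(2,2-dimethylpropane-1,3-diyl) ketal | O=C1C[C@@]2(C)CC3(OCC(C)(C)CO3)C[C@@]2(C)C1 | intermediate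
3 | hydrazone of monoketal 2 | NN=C1C[C@@]2(C)CC3(OCC(C)(C)CO3)C[C@@]2(C)C1 | intermediate
4 | cis-1,5-dimethylbicyclo[3.3.0]octan-3-one 2,2-dimethylpropane-1,3-diyl ketal | C1C[C@@]2(C)CC3(OCC(C)(C)CO3)C[C@@]2(C)C1 | intermediate
5 | cis-1,5-dimethylbicyclo[3.3.0]octan-3-one, (3aR,6aS)-3a,6a-dimethylhexahydropentalen-2(1H)-one, meso | O=C1C[C@@]2(C)CCC[C@@]2(C)C1 | intermediate
6 | (4aR,7aR)-4a,7a-dimethylhexahydrocyclopenta[c]pyran-3(1H)-one | O=C1C[C@@]2(C)CCC[C@@]2(C)CO1 | intermediate
7 | (4aR,7aR)-4a,7a-dimethyloctahydrocyclopenta[c]pyran-3-ol (anomer mixture) | OC1C[C@@]2(C)CCC[C@@]2(C)CO1 | intermediate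
8 | 2-bromo-6-methylphenol | Cc1cccc(Br)c1O | starting material
9 | 2-bromo-6-methyl-1,4-benzoquinone | CC1=CC(=O)C=C(Br)C1=O | intermediate
10 | 2-bromo-6-methylbenzene-1,4-diol | Cc1cc(O)cc(Br)c1O | intermediate
11 | 1-bromo-2,5-bis(tert-butyldimethylsilyloxy)-3-methylbenzene | Cc1cc(O[Si](C)(C)C(C)(C)C)cc(Br)c1O[Si](C)(C)C(C)(C)C | intermediate
12 | 2-methyl-2-vinyloxirane (racemic) | CC1(C=C)CO1 | starting material
13 | [2,5-bis(tert-butyldimethylsilyloxy)-3-methylphenyl]magnesium bromide | Cc1cc(O[Si](C)(C)C(C)(C)C)cc([Mg]Br)c1O[Si](C)(C)C(C)(C)C | intermediate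
14 | bromomagnesium 4-[2,5-bis(tert-butyldimethylsilyloxy)-3-methylphenyl]-2-methylbut-2-en-1-olate (E major) | C/C(=C\Cc1cc(O[Si](C)(C)C(C)(C)C)cc(C)c1O[Si](C)(C)C(C)(C)C)CO[Mg]Br | intermediate
15 | methyl 4-[2,5-bis(tert-butyldimethylsilyloxy)-3-methylphenyl]-2-methylbut-2-en-1-yl carbonate (E major drawn) | C/C(=C\Cc1cc(O[Si](C)(C)C(C)(C)C)cc(C)c1O[Si](C)(C)C(C)(C)C)COC(=O)OC | intermediate
16 | rac-2-{1-[2,5-bis(tert-butyldimethylsilyloxy)-3-methylphenyl]-3-methylbut-3-en-2-yl}-4,4,5,5-tetramethyl-1,3,2-dioxaborolane | C=C(C)C(Cc1cc(O[Si](C)(C)C(C)(C)C)cc(C)c1O[Si](C)(C)C(C)(C)C)B1OC(C)(C)C(C)(C)O1 | intermediate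
17 | (Z)-6-[2,5-bis(tert-butyldimethylsilyloxy)-3-methylphenyl]-1-[(1R,2R)-2-(hydroxymethyl)-1,2-dimethylcyclopentyl]-4-methylhex-4-en-2-ol (C2 epimers) | C/C(=C/Cc1cc(O[Si](C)(C)C(C)(C)C)cc(C)c1O[Si](C)(C)C(C)(C)C)CC(O)C[C@@]1(C)CCC[C@@]1(C)CO | intermediate
18 | (1R,2R)-2-{(Z)-6-[2,5-bis(tert-butyldimethylsilyloxy)-3-methylphenyl]-4-methyl-2-oxohex-4-en-1-yl}-1,2-dimethylcyclopentane-1-carbaldehyde | C/C(=C/Cc1cc(O[Si](C)(C)C(C)(C)C)cc(C)c1O[Si](C)(C)C(C)(C)C)CC(=O)C[C@@]1(C)CCC[C@@]1(C)C=O | intermediate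
19 | 2-methyl-2-(trimethylsilyloxy)but-3-yne | C#CC(C)(C)O[Si](C)(C)C | starting material
20 | (E)-[3-methyl-3-(trimethylsilyloxy)but-1-enyl]zirconocene chloride | C[Si](C)(C)OC(C)(C)/C=C/[Zr](Cl)(C1C=CC=C1)C1C=CC=C1 | intermediate
21 | (E)-methyl[3-methyl-3-(trimethylsilyloxy)but-1-enyl]zinc | C[Zn]/C=C/C(C)(C)O[Si](C)(C)C | intermediate
22 | (Z)-6-[2,5-bis(tert-butyldimethylsilyloxy)-3-methylphenyl]-1-{(1R,2R)-2-[(E)-1-hydroxy-4-methyl-4-(trimethylsilyloxy)pent-2-en-1-yl]-1,2-dimethylcyclopentyl}-4-methylhex-4-en-2-one (carbinol epimers) | C/C(=C/Cc1cc(O[Si](C)(C)C(C)(C)C)cc(C)c1O[Si](C)(C)C(C)(C)C)CC(=O)C[C@@]1(C)CCC[C@@]1(C)C(O)/C=C/C(C)(C)O[Si](C)(C)C | intermediate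
23 | (Z)-6-[2,5-bis(tert-butyldimethylsilyloxy)-3-methylphenyl]-4-methyl-1-{(1R,2R)-1,2-dimethyl-2-[(E)-4-methyl-4-(trimethylsilyloxy)pent-2-enoyl]cyclopentyl}hex-4-en-2-one | C/C(=C/Cc1cc(O[Si](C)(C)C(C)(C)C)cc(C)c1O[Si](C)(C)C(C)(C)C)CC(=O)C[C@@]1(C)CCC[C@@]1(C)C(=O)/C=C/C(C)(C)O[Si](C)(C)C | intermediate
24 | (Z)-6-(2,5-dihydroxy-3-methylphenyl)-1-{(1R,2R)-2-[(E)-4-hydroxy-4-methylpent-2-enoyl]-1,2-dimethylcyclopentyl}-4-methylhex-4-en-2-one | C/C(=C/Cc1cc(O)cc(C)c1O)CC(=O)C[C@@]1(C)CCC[C@@]1(C)C(=O)/C=C/C(C)(C)O | target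

**Step count and risks**

Total steps: 13. Longest linear sequence: 9 (steps 1–4 and 9–13 from 1; equally steps 5–13 from 8).

The three steps most likely to fail:

Step 3, the new desymmetrising Baeyer–Villiger oxidation. Cyclopentanones are poor Baeyer–Villiger substrates, the uncatalysed mCPBA pathway could erode the ee, and the chiral pocket may not distinguish the two CH2 groups well enough. The fallback uses known chemistry and sets out from 5. Enantioselective deprotonation with lithium (R,R)- or (S,S)-bis(1-phenylethyl)amide, LiN[CH(CH3)Ph]2, with Me3SiCl present as internal quench (THF, LiCl, −100 °C), gives the trimethylsilyl enol ether of 5 with its double bond on the side of the S-configured ring-fusion carbon F1. Ozonolysis (O3, CH2Cl2/MeOH, −78 °C) cleaves it to 2-[(1R,2R)-2-formyl-1,2-dimethylcyclopentyl]acetic acid F2, which NaBH4 reduces in the same flask to 2-[(1R,2R)-2-(hydroxymethyl)-1,2-dimethylcyclopentyl]acetic acid F3. TsOH in PhMe then closes F3 to the lactone, and the route is rejoined at 6.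

Step 9, the allylboration of the lactol. The gem-disubstituted lactol 7 may expose too little of its aldehyde form to react with the hindered α-substituted boronate, and a slow reaction could also lower the Z:E ratio. The fallback sets out from 6 and replaces the lactol by an acyclic aldehyde. Ring opening with MeNH(OMe)·HCl/iPrMgCl gives 2-[(1R,2R)-2-(hydroxymethyl)-1,2-dimethylcyclopentyl]-N-methoxy-N-methylacetamide F4. Et3SiCl/imidazole gives its triethylsilyl ether F5, and iBu2AlH at −78 °C gives 2-{(1R,2R)-1,2-dimethyl-2-[(triethylsilyloxy)methyl]cyclopentyl}acetaldehyde F6. Allylboration of F6 with 16 at room temperature gives the mono-triethylsilyl ether of 17 F7. Pyridinium tosylate in MeOH removes the triethylsilyl group, and the route is rejoined at 17.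

Step 11, the alkenylzinc addition. The aldehyde of 18 is flanked by two quaternary carbons and may react slowly, giving time for aldol closure with the neighbouring ketone. The fallback sets out from 19. Hydrozirconation with Cp2Zr(H)Cl followed by I2 gives (E)-4-iodo-2-methyl-2-(trimethylsilyloxy)but-3-ene F8. F8 is then coupled with 18 under Nozaki–Hiyama–Kishi conditions (CrCl2, 1 mol% NiCl2, DMSO/THF, rt). The divalent chromium reagent is selective for aldehydes over ketones and tolerant of hindrance, and the route is rejoined at 22.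

**Further compounds**
F1 | step 3 | trimethylsilyl enol ether of 5 (double bond toward the S-configured ring-fusion carbon) | C[Si](C)(C)OC1=C[C@]2(C)CCC[C@]2(C)C1
F2 | step 3 | 2-[(1R,2R)-2-formyl-1,2-dimethylcyclopentyl]acetic acid | OC(=O)C[C@@]1(C)CCC[C@@]1(C)C=O
F3 | step 3 | 2-[(1R,2R)-2-(hydroxymethyl)-1,2-dimethylcyclopentyl]acetic acid | OC(=O)C[C@@]1(C)CCC[C@@]1(C)CO
F4 | step 9 | 2-[(1R,2R)-2-(hydroxymethyl)-1,2-dimethylcyclopentyl]-N-methoxy-N-methylacetamide | CON(C)C(=O)C[C@@]1(C)CCC[C@@]1(C)CO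
F5 | step 9 | 2-{(1R,2R)-1,2-dimethyl-2-[(triethylsilyloxy)methyl]cyclopentyl}-N-methoxy-N-methylacetamide | CON(C)C(=O)C[C@@]1(C)CCC[C@@]1(C)CO[Si](CC)(CC)CC
F6 | step 9 | 2-{(1R,2R)-1,2-dimethyl-2-[(triethylsilyloxy)methyl]cyclopentyl}acetaldehyde | O=CC[C@@]1(C)CCC[C@@]1(C)CO[Si](CC)(CC)CC
F7 | step 9 | (Z)-6-[2,5-bis(tert-butyldimethylsilyloxy)-3-methylphenyl]-1-{(1R,2R)-1,2-dimethyl-2-[(triethylsilyloxy)methyl]cyclopentyl}-4-methylhex-4-en-2-ol | C/C(=C/Cc1cc(O[Si](C)(C)C(C)(C)C)cc(C)c1O[Si](C)(C)C(C)(C)C)CC(O)C[C@@]1(C)CCC[C@@]1(C)CO[Si](CC)(CC)CC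
F8 | step 11 | (E)-4-iodo-2-methyl-2-(trimethylsilyloxy)but-3-ene | C[Si](C)(C)OC(C)(C)/C=C/I
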